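**Plan**

1. Retrosynthesis: the 11,12-epoxide and the C16 chloride go in last. The γ-lactone is cut at C8–C17 (intramolecular Reformatsky), the ten-membered ring at C5=C6 (ring-closing metathesis), the chain at C7–C8 (oxyallylation) and C1–C2 (aldol), and ring A at C12–C13 and C1–C10.
2. Enabling feature: in ring A the oxygenated C14 lies between C13 and C1, and the oxygenated C12 is 1,3 to C10. A methyl ketone C13–C14(=O)–C1 (two nucleophilic α-carbons) and an enal C12(=O)–C11=C10 (two electrophilic carbons) therefore join in a (3+3) Michael–aldol annulation. O8 is two atoms from C10, so a 2-methylacetoacetate ester on O8 serves as activating group and as a temporary six-membered lactone tether.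
3. Forward order: C9 carbinol, tethered annulation to ring A, removal of the tether (hydrolysis, decarboxylation), C1–C2 aldol, adjustment of oxidation state and alkene position, diacetate, C8 aldehyde and oxyallylation, ten-membered ring by metathesis, lactone by Reformatsky closure, chloride, epoxide.
4. Stereochemistry: C9 from the palladium catalyst; C10 from C9 through the lactone tether; C1 from C10 (aldol anti to the C10 side chain); C2 and C14 from hydride reduction of the 1,3-diketone; C7 from C9 by chelation-controlled oxyallylation (C8 is a relay center, later a ketone); C8 and C17 from the ring-constrained Reformatsky closure; the epoxide from C9–OH direction.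

Key step: step 4

Remark: atom labels C1–C20 are the briarane positions of the target (ring A = C1, C10–C14; ten-membered ring = C1–C10; lactone = C7, C8, C17, C19; C15 on C1, C16 on C5, C20 on C11). It is assumed that the (S,S)-diphosphine of step 1 gives (R)-2 (its mirror image is used otherwise). C1 (until step 10), C11 (until step 12) and C2 of 17 are carried as epimer mixtures and are left open in the SMILES.

**Route**

Step 1
Reactants: 1 2-vinyloxirane (racemic)
Product: 2 (R)-2-(4-methoxybenzyloxy)but-3-en-1-ol
Conditions: 4-methoxybenzyl alcohol (1.1 equiv), Pd2(dba)3·CHCl3 (1 mol %), (1S,2S)-N,N′-bis[2-(diphenylphosphino)benzoyl]cyclohexane-1,2-diamine (3 mol %), Et3B (1 mol %), CH2Cl2, rt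
Reagents that add atoms: 4-methoxybenzyl alcohol, COc1ccc(CO)cc1
Why: Palladium-catalysed asymmetric allylic etherification of the vinyl epoxide (Tsuji–Trost reaction run as a dynamic kinetic asymmetric transformation): the alkoxide is delivered as its boron ate complex to the internal allyl terminus next to the tethering oxygen, and the chiral diphosphine selects one face of the interconverting allyl complexes, which sets C9 (R).

Step 2
Reactants: 2 (R)-2-(4-methoxybenzyloxy)but-3-en-1-ol; 3 methyl 2-methyl-3-oxobutanoate
Product: 4 (R)-2-(4-methoxybenzyloxy)but-3-en-1-yl 2-methyl-3-oxobutanoate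
Conditions: DMAP (0.3 equiv), toluene, 110 °C, 4 Å molecular sieves (removal of MeOH)
Reagents that add atoms: none
Why: DMAP-catalysed transesterification of a β-keto ester (acyl transfer to the primary alcohol, driven by removal of methanol) attaches the 2-methylacetoacetate that will serve as activating group and tether; no lasting stereocenter is formed.

Step 3
Reactants: 4 keto ester; 5 methacrolein
Product: 6 (2R,3E)-2-(4-methoxybenzyloxy)-4-methyl-5-oxopent-3-en-1-yl 2-methyl-3-oxobutanoate
Conditions: 5 (6 equiv), second-generation Hoveyda–Grubbs catalyst RuCl2(H2IMes)(=CH-C6H4-2-O-i-Pr) (5 mol %), CH2Cl2, 40 °C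
Reagents that add atoms: none
Why: Olefin cross metathesis of the terminal alkene with excess methacrolein gives the trisubstituted enal with the formyl group trans to the chain (thermodynamic E isomer), the keto ester and PMB ether being inert to the ruthenium carbene.

Step 4
Reactants: 6 tethered keto ester enal
Product: 8 bicyclic keto lactone (ring A enone fused to the δ-lactone tether), via lactone aldehyde 7 (not isolated)
Conditions: Cs2CO3 (0.2 equiv), MeCN, 0 °C to rt; then pyrrolidine (0.3 equiv), AcOH (0.3 equiv), 50 °C
Reagents that add atoms: none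
Why: Cs2CO3 deprotonates the doubly activated C1 of the keto ester and the enolate adds to C10 of the tethered enal (C1–C10 bond) to give lactone aldehyde 7; pyrrolidinium acetate then condenses the methyl ketone carbon C13 with the formyl carbon C12 (C12–C13 bond) and dehydrates the aldol to enone 8. The closest known reaction type is the Michael–aldol condensation of a β-keto ester with an α,β-unsaturated aldehyde (Robinson-type (3+3) annulation), run here intramolecularly through an ester tether. The δ-lactone closes by 6-exo-trig conjugate addition and ring A by 6-(enolexo)-exo-trig aldol addition followed by E1cB loss of water. C10 is controlled by C9 through the chair-like transition state of the lactone closure, in which C9–H eclipses the enal double bond (allylic 1,3-strain with the C11 methyl) and the C9 PMB ether is pseudo-equatorial and anti to the incoming enolate, so that the new C1–C10 bond is anti to O9 as in the target; C1 and C11 are not controlled and need not be, since C1 is re-formed from its enolate in step 10 and C11 becomes sp2 in step 12. The step needs conjugate addition in preference to carbonyl addition or β-elimination of the ester, which the soft stabilised enolate, the six-membered tether geometry and the mild catalytic base should secure, and regioselective aldol closure, which is secured because C1 is quaternary after the Michael step so that only C13 can enolise toward C12.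

Step 5
Reactants: 8 bicyclic keto lactone
Product: 10 5-[(1R)-2-hydroxy-1-(4-methoxybenzyloxy)ethyl]-4,6-dimethylcyclohex-2-en-1-one, via keto acid 9 (not isolated)
Conditions: LiOH (3 equiv), THF/H2O, 0 °C to rt; then aq HCl to pH 3, 45 °C
Reagents that add atoms: none
Why: Saponification of the δ-lactone (more electrophilic than the vinylogous ring ketone) and decarboxylation of the resulting β-keto acid on acidification remove the temporary tether and activating carboxyl, free the C8 hydroxyl and leave C1 as an enolisable CH(CH3) center.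

Step 6
Reactants: 10 enone alcohol
Product: 11 5-[(1R)-1-(4-methoxybenzyloxy)-2-(triethylsilyloxy)ethyl]-4,6-dimethylcyclohex-2-en-1-one
Conditions: Et3SiCl, imidazole, CH2Cl2, 0 °C
Reagents that add atoms: chlorotriethylsilane, CC[Si](Cl)(CC)CC
Why: Silylation of the primary alcohol; a triethylsilyl ether is chosen because it survives steps 10 to 14 and can be oxidised directly in step 15.

Step 7
Reactants: 12 2-methylenepropane-1,3-diol
Product: 13 2-[(4-methoxybenzyloxy)methyl]prop-2-en-1-ol
Conditions: NaH (1.0 equiv), 4-methoxybenzyl chloride (1.0 equiv), Bu4NI (cat.), THF/DMF, 0 °C to rt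
Reagents that add atoms: 4-methoxybenzyl chloride, COc1ccc(CCl)cc1
Why: Williamson etherification of the symmetrical diol with one equivalent of base gives the mono-PMB ether (statistical reaction, diol and bis-ether are separated and recycled).

Step 8
Reactants: 13 allylic alcohol; 14 triethyl orthoacetate
Product: 15 ethyl 4-[(4-methoxybenzyloxy)methyl]pent-4-enoate
Conditions: 14 (5 equiv), EtCO2H (cat.), 140 °C (EtOH distilled off)
Reagents that add atoms: none
Why: Johnson–Claisen rearrangement (orthoester exchange, then [3,3]-sigmatropic shift through a chair transition state) adds the two-carbon ester (C2, C3) and transposes the alkene to the 1,1-disubstituted position (C5 with its exocyclic CH2).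

Step 9
Reactants: 15 ester
Product: 16 4-[(4-methoxybenzyloxy)methyl]pent-4-enal
Conditions: i-Bu2AlH (1.05 equiv), CH2Cl2, −78 °C; aqueous work-up
Reagents that add atoms: none
Why: Partial reduction of the ester at −78 °C stops at the tetrahedral aluminium alkoxide, which releases the aldehyde only on work-up.

Step 10
Reactants: 11 ring-A enone; 16 aldehyde
Product: 17 aldol adduct (quaternary C1, new chain trans to the C10 side chain)
Conditions: LiN(i-Pr)2 (1.1 equiv), THF, −78 °C; then 16; aq NH4Cl at −78 °C
Reagents that add atoms: none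
Why: Kinetic deprotonation of the enone at the α′ carbon C1 and aldol addition of the cross-conjugated Li enolate to the aldehyde: the electrophile enters on the ring face opposite to the C10 side chain, which sets the quaternary C1 with C2 trans to C9, while the carbinol configuration at C2 does not matter because it is oxidised in step 11.

Step 11
Reactants: 17 aldol adduct
Product: 18 1,3-diketone (C2 and C14 ketones, conjugated ring enone)
Conditions: Dess–Martin periodinane (1.5 equiv), CH2Cl2, rt
Reagents that add atoms: none
Why: Dess–Martin oxidation of the hindered secondary alcohol under neutral conditions gives the 1,3-diketone without retro-aldol cleavage.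

Step 12
Reactants: 18 1,3-diketone
Product: 19 β,γ-unsaturated 1,3-diketone (C11=C12 alkene)
Conditions: KN(SiMe3)2 (2.5 equiv), THF, −78 to −40 °C; then AcOH (5 equiv) in THF, −78 °C
Reagents that add atoms: none
Why: Deconjugative protonation: the strong amide base enolises the side-chain ketone toward C3 and removes the γ-proton at C11 of the enone (C1 has no proton left), and kinetic protonation of the extended dienolate at the α-carbon C13 gives the β,γ-unsaturated ketone with the C11=C12 alkene, erasing the C11 stereocenter.

Step 13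
Reactants: 19 β,γ-unsaturated 1,3-diketone
Product: 20 2,14-syn diol
Conditions: LiBH(s-Bu)3 (2.6 equiv), THF, −78 °C; aq NH4Cl
Reagents that add atoms: none
Why: Substrate-controlled reduction of both ketones by a bulky hydride: the ring carbonyl is attacked on the face away from the branched C2 substituent of the quaternary C1 (C14–OH cis to C2) and the side-chain carbonyl, held in a Li chelate with O14, on the face away from C10, which should give the 2,14-syn diol with both carbinols as in the target.

Step 14
Reactants: 20 diol
Product: 21 2,14-diacetate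
Conditions: Ac2O, DMAP (0.2 equiv), pyridine, 40 °C
Reagents that add atoms: acetic anhydride, CC(=O)OC(C)=O
Why: DMAP-catalysed acetylation of the two hindered secondary alcohols installs the C2 and C14 acetates of the target.

Step 15
Reactants: 21 diacetate
Product: 22 C8 aldehyde
Conditions: (COCl)2 (4 equiv), DMSO (8 equiv), CH2Cl2, −78 to −30 °C; then Et3N, to 0 °C
Reagents that add atoms: none
Why: Swern oxidation applied to a primary triethylsilyl ether (the chlorosulfonium reagent cleaves the Si–O bond and oxidises the primary position in one operation), under conditions that leave acetates and PMB ethers untouched and do not epimerise C9.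

Step 16
Reactants: 23 allyl tert-butyldimethylsilyl ether
Product: 24 (Z)-tributyl[3-(tert-butyldimethylsilyloxy)allyl]stannane
Conditions: s-BuLi (1.1 equiv), THF/HMPA, −78 °C; then Bu3SnCl
Reagents that add atoms: tributyltin chloride, CCCC[Sn](Cl)(CCCC)CCCC
Why: γ-Stannylation of the lithiated allyl silyl ether gives the (Z)-γ-silyloxyallylstannane, the cis geometry resulting from internal O–Li coordination in the allyl anion.

Step 17
Reactants: 22 C8 aldehyde; 24 stannane
Product: 25 oxyallylation product (C7–OTBS, C8–OH, C9–OPMB all syn; vinyl on C7)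
Conditions: MgBr2·OEt2 (3 equiv), CH2Cl2, −25 to 0 °C
Reagents that add atoms: none
Why: Chelation-controlled oxyallylation of the α-alkoxy aldehyde: MgBr2 bridges the carbonyl and the C9 PMB ether so that the stannane adds on the face away from C10 (C8–O syn to C9–O), and the open antiperiplanar transition state makes C7–O syn to C8–O, so that C7–O and C9–O are 1,3-syn as in the target (C8 is a relay center that becomes a ketone in step 19).

Step 18
Reactants: 25 diene
Product: 26 ten-membered carbocycle fused to ring A
Conditions: second-generation Grubbs catalyst RuCl2(H2IMes)(PCy3)(=CHPh) (10 mol %), toluene (1 mM), 80 °C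
Reagents that add atoms: none
Why: Ring-closing metathesis between the vinyl group and the 1,1-disubstituted alkene closes the ten-membered ring across the trans C1/C10 substituents of ring A, and the ring size enforces the trisubstituted alkene with C4 and C7 cis.

Step 19
Reactants: 26 macrocyclic alcohol
Product: 27 C8 ketone
Conditions: Dess–Martin periodinane (1.5 equiv), CH2Cl2, rt
Reagents that add atoms: none
Why: Dess–Martin oxidation of the C8 carbinol under neutral conditions gives the α,α′-dioxygenated ketone without epimerising C7 or C9.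

Step 20
Reactants: 27 C8 ketone
Product: 28 C7 hydroxy ketone
Conditions: HF·pyridine, pyridine, THF, 0 °C to rt
Reagents that add atoms: none
Why: Fluoride cleavage of the only silyl ether frees the C7 hydroxyl; PMB ethers and acetates are stable to buffered HF·pyridine.

Step 21
Reactants: 28 C7 hydroxy ketone; 29 2-bromopropanoyl bromide (racemic)
Product: 30 C7 2-bromopropanoate
Conditions: 29 (1.5 equiv), pyridine, CH2Cl2, −20 °C
Reagents that add atoms: none
Why: Acylation of the allylic α-hydroxy ketone by the acid bromide under mild base; the bromide-bearing carbon is used as a mixture because it becomes the enolate carbon in step 22.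

Step 22
Reactants: 30 bromo ester
Product: 31 γ-lactone (C8–OH, C17 methyl set)
Conditions: Zn dust (activated with Me3SiCl), THF, 45 °C; aq NH4Cl
Reagents that add atoms: none
Why: Intramolecular Reformatsky reaction: zinc inserts into the C–Br bond and the Zn enolate adds to the neighbouring C8 ketone to close the five-membered lactone, the O7 tether reaching only the carbonyl face that keeps C6 and C9 anti in the ten-membered ring (C8–OH cis to C6) and the C17 methyl taking the position remote from C9; zinc is preferred to stronger single-electron reductants that would cleave the α-acyloxy ketone.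

Step 23
Reactants: 31 bis-PMB lactone
Product: 32 8,9,16-triol
Conditions: DDQ (3 equiv), CH2Cl2/pH 7 buffer (10:1), 0 °C to rt
Reagents that add atoms: none
Why: Oxidative removal of both PMB ethers (benzylic hydride abstraction by DDQ, hydrolysis of the oxocarbenium ions by the water present) liberates the C9 and C16 hydroxyls without touching acetates, lactone or alkenes.

Step 24
Reactants: 32 triol
Product: 33 C16 chloride
Conditions: N-chlorosuccinimide (1.3 equiv), Me2S (1.5 equiv), CH2Cl2, −20 to 0 °C
Reagents that add atoms: N-chlorosuccinimide, O=C1CCC(=O)N1Cl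
Why: Corey–Kim chlorination: only the primary allylic alkoxysulfonium ion is displaced by chloride, whereas the secondary C9 and tertiary C8 hydroxyls are returned unchanged on work-up.

Step 25
Reactants: 33 C16 chloride
Product: 34 target CNP0308390.1
Conditions: VO(acac)2 (5 mol %), t-BuOOH (1.5 equiv), CH2Cl2, 0 °C to rt
Reagents that add atoms: tert-butyl hydroperoxide, CC(C)(C)OO
Why: Hydroxyl-directed epoxidation: the vanadium alkoxide of the homoallylic C9–OH delivers the peroxide oxygen to the face of the electron-rich C11=C12 alkene on which C9 sits, giving the 11,12-epoxide cis to C9, while the C5=C6 alkene is deactivated by the allylic chloride and the lactone oxygen.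

**Compound list**

1 | 2-vinyloxirane (butadiene monoepoxide, racemic) | C=CC1CO1 | starting material
2 | (R)-2-(4-methoxybenzyloxy)but-3-en-1-ol | C=C[C@@H](OCc1ccc(OC)cc1)CO | intermediate
3 | methyl 2-methyl-3-oxobutanoate (racemic) | COC(=O)C(C)C(C)=O | starting material
4 | (R)-2-(4-methoxybenzyloxy)but-3-en-1-yl 2-methyl-3-oxobutanoate (epimers at the keto ester carbon) | C=C[C@@H](OCc1ccc(OC)cc1)COC(=O)C(C)C(C)=O | intermediate
5 | methacrolein (2-methylprop-2-enal) | C=C(C)C=O | starting material
6 | (2R,3E)-2-(4-methoxybenzyloxy)-4-methyl-5-oxopent-3-en-1-yl 2-methyl-3-oxobutanoate | O=C/C(C)=C/[C@@H](OCc1ccc(OC)cc1)COC(=O)C(C)C(C)=O | intermediate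
7 | lactone aldehyde: 3-acetyl-5-(4-methoxybenzyloxy)-3-methyl-4-(1-oxopropan-2-yl)tetrahydropyran-2-one, 4,5-trans (epimers at C1 and C11) | O=C1OC[C@H](OCc2ccc(OC)cc2)[C@@H](C(C)C=O)C1(C)C(C)=O | intermediate
8 | bicyclic keto lactone: 4-(4-methoxybenzyloxy)-5,8a-dimethyl-3,4,4a,5-tetrahydro-1H-isochromene-1,8(8aH)-dione, C9–O trans to the C10–C11 bond (epimers at C1 and C11) | O=C1OC[C@H](OCc2ccc(OC)cc2)[C@H]2C(C)C=CC(=O)C12C | intermediate
9 | keto acid: 6-[(1R)-2-hydroxy-1-(4-methoxybenzyloxy)ethyl]-1,5-dimethyl-2-oxocyclohex-3-ene-1-carboxylic acid | OC[C@H](OCc1ccc(OC)cc1)[C@H]1C(C)C=CC(=O)C1(C)C(=O)O | intermediate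
10 | 5-[(1R)-2-hydroxy-1-(4-methoxybenzyloxy)ethyl]-4,6-dimethylcyclohex-2-en-1-one (C10 as in the target; epimers at C1 and C11) | OC[C@H](OCc1ccc(OC)cc1)[C@H]1C(C)C=CC(=O)C1C | intermediate
11 | 5-[(1R)-1-(4-methoxybenzyloxy)-2-(triethylsilyloxy)ethyl]-4,6-dimethylcyclohex-2-en-1-one | CC[Si](CC)(CC)OC[C@H](OCc1ccc(OC)cc1)[C@H]1C(C)C=CC(=O)C1C | intermediate
12 | 2-methylenepropane-1,3-diol | C=C(CO)CO | starting material
13 | 2-[(4-methoxybenzyloxy)methyl]prop-2-en-1-ol | C=C(CO)COCc1ccc(OC)cc1 | intermediate
14 | triethyl orthoacetate | CCOC(C)(OCC)OCC | starting material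
15 | ethyl 4-[(4-methoxybenzyloxy)methyl]pent-4-enoate | CCOC(=O)CCC(=C)COCc1ccc(OC)cc1 | intermediate
16 | 4-[(4-methoxybenzyloxy)methyl]pent-4-enal | O=CCCC(=C)COCc1ccc(OC)cc1 | intermediate
17 | aldol adduct: enone 11 bearing at C1 the 1-hydroxy-4-[(4-methoxybenzyloxy)methyl]pent-4-en-1-yl chain, trans to the C10 side chain (epimers at C2 and C11) | CC[Si](CC)(CC)OC[C@H](OCc1ccc(OC)cc1)[C@H]1C(C)C=CC(=O)[C@]1(C)C(O)CCC(=C)COCc1ccc(OC)cc1 | intermediate
18 | 1,3-diketone: 6-{4-[(4-methoxybenzyloxy)methyl]pent-4-enoyl}-5-[(1R)-1-(4-methoxybenzyloxy)-2-(triethylsilyloxy)ethyl]-4,6-dimethylcyclohex-2-en-1-one, acyl group trans to the C10 side chain (epimers at C11) | CC[Si](CC)(CC)OC[C@H](OCc1ccc(OC)cc1)[C@H]1C(C)C=CC(=O)[C@]1(C)C(=O)CCC(=C)COCc1ccc(OC)cc1 | intermediate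
19 | β,γ-unsaturated diketone: 6-{4-[(4-methoxybenzyloxy)methyl]pent-4-enoyl}-5-[(1R)-1-(4-methoxybenzyloxy)-2-(triethylsilyloxy)ethyl]-4,6-dimethylcyclohex-3-en-1-one, acyl group trans to the C10 side chain | CC[Si](CC)(CC)OC[C@H](OCc1ccc(OC)cc1)[C@H]1C(C)=CCC(=O)[C@]1(C)C(=O)CCC(=C)COCc1ccc(OC)cc1 | intermediate
20 | 2,14-syn diol from 19 (C14–OH cis to the C2 chain on ring A; C1, C2, C9, C10, C14 as in the target) | CC[Si](CC)(CC)OC[C@H](OCc1ccc(OC)cc1)[C@H]1C(C)=CC[C@H](O)[C@]1(C)[C@H](O)CCC(=C)COCc1ccc(OC)cc1 | intermediate
21 | 2,14-diacetate of 20 | CC[Si](CC)(CC)OC[C@H](OCc1ccc(OC)cc1)[C@H]1C(C)=CC[C@H](OC(C)=O)[C@]1(C)[C@H](OC(C)=O)CCC(=C)COCc1ccc(OC)cc1 | intermediate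
22 | C8 aldehyde: 21 with CH2OSiEt3 replaced by CHO | O=C[C@H](OCc1ccc(OC)cc1)[C@H]1C(C)=CC[C@H](OC(C)=O)[C@]1(C)[C@H](OC(C)=O)CCC(=C)COCc1ccc(OC)cc1 | intermediate
23 | allyl tert-butyldimethylsilyl ether | C=CCO[Si](C)(C)C(C)(C)C | starting material
24 | (Z)-tributyl[3-(tert-butyldimethylsilyloxy)allyl]stannane | CCCC[Sn](CCCC)(CCCC)C/C=C\O[Si](C)(C)C(C)(C)C | intermediate
25 | oxyallylation product: C7–OTBS, C8–OH and C9–OPMB all syn, vinyl group on C7, 1,1-disubstituted alkene at C5 | C=C[C@H](O[Si](C)(C)C(C)(C)C)[C@@H](O)[C@H](OCc1ccc(OC)cc1)[C@H]1C(C)=CC[C@H](OC(C)=O)[C@]1(C)[C@H](OC(C)=O)CCC(=C)COCc1ccc(OC)cc1 | intermediate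
26 | ten-membered carbocycle trans-fused to ring A: 2,14-diacetoxy, 7-OTBS, 8-OH, 9-OPMB, 16-OPMB; C5=C6 with C4 and C7 cis; C11=C12 | CC(=O)O[C@H]1CC=C(C)[C@@H]2[C@@H](OCc3ccc(OC)cc3)[C@H](O)[C@H](/C=C(/COCc3ccc(OC)cc3)CC[C@@H](OC(C)=O)[C@@]12C)O[Si](C)(C)C(C)(C)C | intermediate
27 | C8 ketone of 26 | CC(=O)O[C@H]1CC=C(C)[C@@H]2[C@@H](OCc3ccc(OC)cc3)C(=O)[C@H](/C=C(/COCc3ccc(OC)cc3)CC[C@@H](OC(C)=O)[C@@]12C)O[Si](C)(C)C(C)(C)C | intermediate
28 | C7 hydroxy ketone (27 without the silyl group) | CC(=O)O[C@H]1CC=C(C)[C@@H]2[C@@H](OCc3ccc(OC)cc3)C(=O)[C@H](/C=C(/COCc3ccc(OC)cc3)CC[C@@H](OC(C)=O)[C@@]12C)O | intermediate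
29 | 2-bromopropanoyl bromide (racemic) | CC(Br)C(Br)=O | starting material
30 | C7 2-bromopropanoate of 28 (both epimers at the bromide carbon) | CC(=O)O[C@H]1CC=C(C)[C@@H]2[C@@H](OCc3ccc(OC)cc3)C(=O)[C@H](/C=C(/COCc3ccc(OC)cc3)CC[C@@H](OC(C)=O)[C@@]12C)OC(=O)C(C)Br | intermediate
31 | γ-lactone: 9,16-di-O-PMB ether of triol 32 (C7, C8, C17 as in the target) | CC(=O)O[C@H]1CC=C(C)[C@@H]2[C@@H](OCc4ccc(OC)cc4)[C@@]3(O)[C@H](/C=C(/COCc4ccc(OC)cc4)CC[C@@H](OC(C)=O)[C@@]12C)OC(=O)[C@@H]3C | intermediate
32 | 8,9,16-triol: the target with a C11=C12 alkene in place of the epoxide and OH in place of Cl at C16 | CC(=O)O[C@H]1CC=C(C)[C@@H]2[C@@H](O)[C@@]3(O)[C@H](/C=C(/CO)CC[C@@H](OC(C)=O)[C@@]12C)OC(=O)[C@@H]3C | intermediate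
33 | C16 chloride: the target with a C11=C12 alkene in place of the epoxide | CC(=O)O[C@H]1CC=C(C)[C@@H]2[C@@H](O)[C@@]3(O)[C@H](/C=C(/CCl)CC[C@@H](OC(C)=O)[C@@]12C)OC(=O)[C@@H]3C | intermediate
34 | CNP0308390.1 | CC(=O)O[C@H]1C[C@@H]2O[C@]2(C)[C@@H]2[C@@H](O)[C@@]3(O)[C@H](/C=C(/CCl)CC[C@@H](OC(C)=O)[C@@]12C)OC(=O)[C@@H]3C | target

**Step count and risks**

Total step count: 25 (steps 7–9 make aldehyde 16, step 16 makes stannane 24). Longest linear sequence: 21 steps (1–6, 10–15, 17–25).

Steps most likely to fail:

Step 18. What may go wrong: oligomerisation by intermolecular metathesis, or no closure because of transannular strain on forming the trisubstituted ten-membered alkene. Fallback (the lactone is built first so that a rigid vinyl lactone is cyclised): it sets out from 25. Dess–Martin oxidation gives the acyclic C8 ketone F5; HF·pyridine frees the C7 hydroxyl to give the hydroxy ketone F6; acylation with 29 and pyridine gives the bromo ester F7; activated Zn in THF closes the vinyl γ-lactone F8 by Reformatsky addition. Ring-closing metathesis of F8 (second-generation Grubbs catalyst, toluene, high dilution) then comes back to the route at 31.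

Step 4. What may go wrong: poor facial selectivity of the conjugate addition at C10, or loss of material by attack at the formyl carbon or β-elimination of the keto ester from the enal. Fallback (intermolecular annulation under amine catalyst control in place of the tether): it sets out from 2. Silylation (Et3SiCl, imidazole) gives the triethylsilyl ether F1, and cross metathesis with 5 gives the enal F2. F2 and 3 with 9-amino-9-deoxy-epi-quinidine or 9-amino-9-deoxy-epi-quinine trifluoroacetate (20 mol %, the pseudoenantiomer that delivers the S center at C10) in toluene, then TsOH, give the cyclohexenone methyl ester F3 by iminium-mediated Michael addition and aldol condensation; the amine shields one enal face and the anti preference of the γ-alkoxy group is expected to reinforce it. Krapcho demethoxycarbonylation (LiCl, wet DMSO, 140 °C) comes back to the route at 11.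

Step 13. What may go wrong: hydride delivery to the side-chain carbonyl without chelation, which would erode the syn-diol selectivity. Fallback (stepwise, hydroxyl-directed): it sets out from 19. One equivalent of LiBH(s-Bu)3 at −90 °C reduces the more reactive ring ketone to the ring carbinol hydroxy ketone F4. A Narasaka–Prasad reduction (Et2BOMe, NaBH4, THF/MeOH, −78 °C) then delivers the side-chain carbinol syn to the C14 hydroxyl through the boron chelate and comes back to the route at 20.

Further compounds
F1 | step 4 | (R)-triethyl{[2-(4-methoxybenzyloxy)but-3-en-1-yl]oxy}silane | C=C[C@@H](OCc1ccc(OC)cc1)CO[Si](CC)(CC)CC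
F2 | step 4 | (R,E)-4-(4-methoxybenzyloxy)-2-methyl-5-(triethylsilyloxy)pent-2-enal | O=C/C(C)=C/[C@@H](OCc1ccc(OC)cc1)CO[Si](CC)(CC)CC
F3 | step 4 | methyl 6-[(1R)-1-(4-methoxybenzyloxy)-2-(triethylsilyloxy)ethyl]-1,5-dimethyl-2-oxocyclohex-3-ene-1-carboxylate (epimers at C1 and C11) | CC[Si](CC)(CC)OC[C@H](OCc1ccc(OC)cc1)[C@H]1C(C)C=CC(=O)C1(C)C(=O)OC
F4 | step 13 | ring carbinol hydroxy ketone (C14–OH cis to the acyl chain, C2 ketone) | CC[Si](CC)(CC)OC[C@H](OCc1ccc(OC)cc1)[C@H]1C(C)=CC[C@H](O)[C@]1(C)C(=O)CCC(=C)COCc1ccc(OC)cc1
F5 | step 18 | acyclic C8 ketone of 25 | C=C[C@H](O[Si](C)(C)C(C)(C)C)C(=O)[C@H](OCc1ccc(OC)cc1)[C@H]1C(C)=CC[C@H](OC(C)=O)[C@]1(C)[C@H](OC(C)=O)CCC(=C)COCc1ccc(OC)cc1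
F6 | step 18 | acyclic C7 hydroxy ketone | C=C[C@H](O)C(=O)[C@H](OCc1ccc(OC)cc1)[C@H]1C(C)=CC[C@H](OC(C)=O)[C@]1(C)[C@H](OC(C)=O)CCC(=C)COCc1ccc(OC)cc1
F7 | step 18 | acyclic C7 2-bromopropanoate | C=C[C@H](OC(=O)C(C)Br)C(=O)[C@H](OCc1ccc(OC)cc1)[C@H]1C(C)=CC[C@H](OC(C)=O)[C@]1(C)[C@H](OC(C)=O)CCC(=C)COCc1ccc(OC)cc1
F8 | step 18 | acyclic vinyl γ-lactone diene (C7, C8, C17 as in 31) | C=C[C@@H]1OC(=O)[C@H](C)[C@@]1(O)[C@H](OCc1ccc(OC)cc1)[C@H]1C(C)=CC[C@H](OC(C)=O)[C@]1(C)[C@H](OC(C)=O)CCC(=C)COCc1ccc(OC)cc1
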